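**Retrosynthetic overview**
1. Target 23 ⇐ tricyclic siloxane 22 by fluoride: a Si(iPr)2 unit that ties O5 to C4 is a temporary ring, and a second silyl group protects O8; both leave together.
2. 22 ⇐ aryl iodide 21 in one Pd-catalysed, ligand-controlled domino: the aryl–Pd at C4a adds across an ethyne tethered to O5 (C4–C4a), the cis-alkenyl–Pd inserts the enol ether on O1 (C3–C2, pyran ring, C2 stereocentre), and formate turns Pd–CH2 into the C2 methyl.
3. Enabling feature: in the benzene ring C4a lies between the oxygen-bearing carbons C5 and C8a, so the alkyne and the enol ether hang from O5 and O1 on either side of one C–Pd bond; C2 of the pyran ring is fully substituted and carries a methyl group, so the cascade can end on a Pd–CH2 with no β-hydrogen.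
4. 21 ⇐ quinonyl ester 16 (reduction/silylation, one double Ti methylenation that makes both the enol ether and the exocyclic methylene, silyl exchange with two equivalents of silyl chloride 14) ⇐ iodohydroxyquinone 11 + keto acid 8; the quinone level tells O1 apart from O5 and O8.
5. 8 ⇐ octalone 7 ⇐ 2,6-dimethylcyclohexanone 1: a chiral-imine Michael addition sets the quaternary centre, a temporary cyclohexenone ring lets the secondary methyl equilibrate, and RuO4 cuts it open. Ring order: cyclohexane (bought) → temporary cyclohexenone → benzene (bought as quinone) → oxasilole and pyran together in step 12.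

Key step: step 12

Assumption: (R)-BINAP is taken as the ligand antipode that leads to the (S) centre at C2; if the sense of induction is the opposite, (S)-BINAP is used and nothing else changes.

**Step 1**
Reactants: 1 2,6-dimethylcyclohexanone (cis/trans mixture); 2 (S)-1-phenylethylamine
Product: 3 (1S)-N-(2,6-dimethylcyclohexylidene)-1-phenylethanamine
Conditions: TsOH (cat.), toluene, reflux, Dean–Stark
Reagents that add atoms: none
Why: Acid-catalysed ketimine condensation with azeotropic removal of water; the α-centres equilibrate through the enamine and need no control here.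

**Step 2**
Reactants: 3 (1S)-N-(2,6-dimethylcyclohexylidene)-1-phenylethanamine; 4 methyl vinyl ketone
Product: 6 (2R)-2,6-dimethyl-2-(3-oxobutyl)cyclohexan-1-one (both C6 epimers), via Michael-adduct imine 5 (not isolated)
Conditions: 4 (1.2 equiv), THF, rt, 3 d; then 10% aq AcOH, rt
Reagents that add atoms: water, O
Why: d'Angelo deracemising Michael addition, in which the secondary enamine tautomer of 3 adds to the enone through a compact aza-ene-like transition state on the face away from the phenyl group of the auxiliary, which should set the quaternary centre as R before hydrolysis releases the amine.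

**Step 3**
Reactants: 6 (2R)-2,6-dimethyl-2-(3-oxobutyl)cyclohexan-1-one
Product: 7 (4aR,8R)-4a,8-dimethyl-4,4a,5,6,7,8-hexahydronaphthalen-2(3H)-one
Conditions: NaOMe (0.3 equiv), MeOH, 60 °C, to equilibrium; chromatography, minor C8 epimer resubmitted
Reagents that add atoms: none
Why: Intramolecular aldol condensation (second half of a Robinson annulation) closes the temporary cyclohexenone ring, and C8 epimerises through the dienolate to the isomer with the equatorial methyl trans to the axial angular methyl, since the cis isomer needs a syn-diaxial Me/Me contact or a less stable ring-flipped conformer (thermodynamic control).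

**Step 4**
Reactants: 7 (4aR,8R)-4a,8-dimethyl-4,4a,5,6,7,8-hexahydronaphthalen-2(3H)-one
Product: 8 3-[(1R,3R)-1,3-dimethyl-2-oxocyclohexyl]propanoic acid
Conditions: RuCl3·xH2O (2 mol %), NaIO4 (4.5 equiv), EtOAc/MeCN/H2O, 0 °C to rt
Reagents that add atoms: sodium periodate, [Na+].[O-]I(=O)(=O)=O; water, O
Why: RuO4 oxidative cleavage of the enone C=C gives the ring ketone and an α-keto acid that is decarboxylated oxidatively to the acid one carbon shorter, and the near-neutral medium should leave the α-methyl ketone centre untouched.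

**Step 5**
Reactants: 9 2,5-dimethoxy-1,4-benzoquinone
Product: 10 2-hydroxy-5-methoxy-1,4-benzoquinone
Conditions: NaOH (1.05 equiv), H2O/MeOH, rt; then 1 M HCl
Reagents that add atoms: sodium hydroxide, [Na+].[OH-]
Why: Addition–elimination of hydroxide at a vinylogous ester carbon; the hydroxyquinone anion that forms is deactivated, so the second methoxy group should survive.

**Step 6**
Reactants: 10 2-hydroxy-5-methoxy-1,4-benzoquinone
Product: 11 2-hydroxy-3-iodo-5-methoxy-1,4-benzoquinone
Conditions: NIS (1.05 equiv), MeCN, 0 °C to rt, dark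
Reagents that add atoms: N-iodosuccinimide, O=C1CCC(=O)N1I
Why: Electrophilic iodination of the enolised 1,3-dicarbonyl unit at C3 (the reaction that gives 3-halolawsones), while C6 is only the β-carbon of a vinylogous ester and far less nucleophilic.

**Step 7**
Reactants: 12 dichlorodi(propan-2-yl)silane; 13 ethynylmagnesium bromide
Product: 14 chloro(ethynyl)di(propan-2-yl)silane
Conditions: 13 (0.5 M in THF, 1.0 equiv) added to 12, THF, −78 °C to rt; distillation
Reagents that add atoms: none
Why: Nucleophilic substitution at silicon by an alkynyl Grignard reagent, with the two isopropyl groups slowing the second substitution so that the monochloride can be isolated.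

**Step 8**
Reactants: 8 3-[(1R,3R)-1,3-dimethyl-2-oxocyclohexyl]propanoic acid; 11 2-hydroxy-3-iodo-5-methoxy-1,4-benzoquinone
Product: 16 3-iodo-5-methoxy-1,4-benzoquinon-2-yl 3-[(1R,3R)-1,3-dimethyl-2-oxocyclohexyl]propanoate, via acid chloride 15 (not isolated)
Conditions: (COCl)2, DMF (cat.), CH2Cl2, 0 °C, evaporate; then 11, Et3N, CH2Cl2, −20 °C
Reagents that add atoms: none
Why: O-acylation of the vinylogous acid, as in the preparation of 2-acyloxy-1,4-naphthoquinones from lawsone; only the hydroxyquinone oxygen (the future O1) is acylated because O5 and O8 are still carbonyl oxygens.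

**Step 9**
Reactants: 16 3-iodo-5-methoxy-1,4-benzoquinon-2-yl 3-[(1R,3R)-1,3-dimethyl-2-oxocyclohexyl]propanoate
Product: 18 2-iodo-4-methoxy-3,6-bis(trimethylsilyloxy)phenyl 3-[(1R,3R)-1,3-dimethyl-2-oxocyclohexyl]propanoate, via hydroquinone monoester 17 (not isolated)
Conditions: Na2S2O4 (3 equiv), EtOAc/H2O, rt, 5 min; dry; then BSA (3 equiv), CH2Cl2, rt
Reagents that add atoms: N,O-bis(trimethylsilyl)acetamide, CC(=N[Si](C)(C)C)O[Si](C)(C)C
Why: Dithionite reduction of the quinone followed by base-free silylation of both phenols, which should be faster than the base-catalysed 1,2-acyl shift of the catechol-type monoester.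

**Step 10**
Reactants: 18 2-iodo-4-methoxy-3,6-bis(trimethylsilyloxy)phenyl 3-[(1R,3R)-1,3-dimethyl-2-oxocyclohexyl]propanoate
Product: 19 1-({4-[(1R,3R)-1,3-dimethyl-2-methylidenecyclohexyl]but-1-en-2-yl}oxy)-2-iodo-4-methoxy-3,6-bis(trimethylsilyloxy)benzene
Conditions: Cp2TiMe2 (5 equiv), toluene/THF, 65 °C, dark; filtration through basic Al2O3
Reagents that add atoms: dimethyltitanocene Cp2TiMe2, C[Ti](C)(C1C=CC=C1)C1C=CC=C1
Why: Petasis methylenation converts the aryl ester into the aryl 1-alkylvinyl ether and the hindered ring ketone into the exocyclic methylene in one operation under non-basic conditions, so the α-methyl centre should not epimerise and the aryl iodide and silyl ethers are inert.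

**Step 11**
Reactants: 19 1-({4-[(1R,3R)-1,3-dimethyl-2-methylidenecyclohexyl]but-1-en-2-yl}oxy)-2-iodo-4-methoxy-3,6-bis(trimethylsilyloxy)benzene; 14 chloro(ethynyl)di(propan-2-yl)silane (two equivalents are incorporated, one on each phenol oxygen)
Product: 21 1-({4-[(1R,3R)-1,3-dimethyl-2-methylidenecyclohexyl]but-1-en-2-yl}oxy)-3,6-bis{[ethynyldi(propan-2-yl)silyl]oxy}-2-iodo-4-methoxybenzene, via free hydroquinone 20 (not isolated)
Conditions: K2CO3 (0.2 equiv), MeOH, 0 °C, argon; evaporate; then 14 (2.5 equiv, of which two are incorporated), imidazole (5 equiv), DMF, 0 °C to rt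
Reagents that add atoms: chloro(ethynyl)di(propan-2-yl)silane 14 (the second equivalent, which silylates the other phenol oxygen), C#C[Si](Cl)(C(C)C)C(C)C
Why: Methanolysis of the two labile aryl trimethylsilyl ethers and imidazole-mediated resilylation of both phenols, each by one equivalent of 14 (O5 receives the tether, O8 a protecting group of the same kind, so the two oxygens need not be told apart), kept basic throughout so that the C8 phenol cannot add to the acid-sensitive enol ether next to it; the terminal alkynes are brought in only now because they would not survive the titanium methylidene.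

**Step 12**
Reactants: 21 1-({4-[(1R,3R)-1,3-dimethyl-2-methylidenecyclohexyl]but-1-en-2-yl}oxy)-3,6-bis{[ethynyldi(propan-2-yl)silyl]oxy}-2-iodo-4-methoxybenzene
Product: 22 tricyclic siloxane: (2S)-2-{2-[(1R,3R)-1,3-dimethyl-2-methylidenecyclohexyl]ethyl}-6-methoxy-2-methyl-2H-chromene in which C4 and O5 are bridged by a di(propan-2-yl)silylene unit (1,2-oxasilole ring) and O8 carries the ethynyldi(propan-2-yl)silyl group
Conditions: Pd2(dba)3 (5 mol %), (R)-BINAP (12 mol %), HCO2Na (1.5 equiv), DMA, 90 °C, 0.01 M, argon
Reagents that add atoms: none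
Why: Proposed new method: zerovalent palladium inserts into the C4a–I bond, the aryl–Pd adds syn across the silicon-tethered ethyne (5-exo-dig, closing the 1,2-oxasilole ring and forming C4a–C4), and the alkenyl–Pd, held cis to the arene and next to O1, inserts the 1,1-disubstituted enol ether at its oxygen-bearing carbon (6-exo-trig, closing the pyran ring and forming C3–C2); the Pd–CH2 group so formed has no β-hydrogen and is reduced by formate to the C2 methyl. The closest known reaction types are the palladium cyclisation/hydride-capture cascades of enynes and the enantioselective intramolecular reductive Heck reaction that builds quaternary centres from 1,1-disubstituted alkenes; new here is an alkenyl–Pd insertion into an aryl enol ether that gives a tertiary aryl ether centre under ligand control. The C2 stereocentre is set in the alkene insertion by the chiral bisphosphine on palladium (catalyst control, the cyclohexane centres being too remote to matter), the two faces differing in whether the side chain or the CH2 terminus points into the ligand pocket. Chemoselectivity comes from the substrate: direct attack of the aryl–Pd on the enol ether would need a 4-exo or 5-endo closure, the alkyne insertion can only be exo, and the second silyl ethyne on O8 is out of reach. Hydride capture before the second ring closes is held back by the low solubility of HCO2Na in DMA and by dilution. Once the Pd–CH2 group exists, its reduction by formate has to outrun β-aryloxide elimination (which would reopen the pyran ring) and insertion into the hindered exocyclic methylene.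

**Step 13**
Reactants: 22 tricyclic siloxane
Product: 23 (2S)-2-{2-[(1R,3R)-1,3-dimethyl-2-methylidenecyclohexyl]ethyl}-6-methoxy-2-methyl-2H-chromene-5,8-diol
Conditions: TBAF (1 M in THF, 6 equiv), THF, 60 °C, argon; then aq NH4Cl/Na2S2O4
Reagents that add atoms: none
Why: Fluoride cleaves both Si–O bonds and, through the pentacoordinate fluorosilicate, the vinylic C4–Si bond by protodesilylation (known for cyclic alkenyl siloxanes), so tether and protecting group leave together without touching a stereocentre, and the dithionite wash keeps the product at the hydroquinone level.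

**Compound list**
1 | 2,6-dimethylcyclohexanone | CC1CCCC(C)C1=O | starting material
2 | (S)-1-phenylethylamine | C[C@H](N)c1ccccc1 | starting material
3 | (1S)-N-(2,6-dimethylcyclohexylidene)-1-phenylethanamine | CC1CCCC(C)C1=N[C@@H](C)c1ccccc1 | intermediate
4 | methyl vinyl ketone | CC(=O)C=C | starting material
5 | (1S)-N-[(2R)-2,6-dimethyl-2-(3-oxobutyl)cyclohexylidene]-1-phenylethanamine | CC(=O)CC[C@@]1(C)CCCC(C)C1=N[C@@H](C)c1ccccc1 | intermediate
6 | (2R)-2,6-dimethyl-2-(3-oxobutyl)cyclohexan-1-one | CC(=O)CC[C@@]1(C)CCCC(C)C1=O | intermediate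
7 | (4aR,8R)-4a,8-dimethyl-4,4a,5,6,7,8-hexahydronaphthalen-2(3H)-one | O=C1C=C2[C@H](C)CCC[C@]2(C)CC1 | intermediate
8 | 3-[(1R,3R)-1,3-dimethyl-2-oxocyclohexyl]propanoic acid | O=C1[C@H](C)CCC[C@]1(C)CCC(O)=O | intermediate
9 | 2,5-dimethoxy-1,4-benzoquinone | COC1=CC(=O)C(OC)=CC1=O | starting material
10 | 2-hydroxy-5-methoxy-1,4-benzoquinone | COC1=CC(=O)C(O)=CC1=O | intermediate
11 | 2-hydroxy-3-iodo-5-methoxy-1,4-benzoquinone | COC1=CC(=O)C(O)=C(I)C1=O | intermediate
12 | dichlorodi(propan-2-yl)silane | CC(C)[Si](Cl)(Cl)C(C)C | starting material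
13 | ethynylmagnesium bromide | C#C[Mg]Br | starting material
14 | chloro(ethynyl)di(propan-2-yl)silane | C#C[Si](Cl)(C(C)C)C(C)C | intermediate
15 | 3-[(1R,3R)-1,3-dimethyl-2-oxocyclohexyl]propanoyl chloride | O=C1[C@H](C)CCC[C@]1(C)CCC(Cl)=O | intermediate
16 | 3-iodo-5-methoxy-1,4-benzoquinon-2-yl 3-[(1R,3R)-1,3-dimethyl-2-oxocyclohexyl]propanoate | COC1=CC(=O)C(OC(=O)CC[C@@]2(C)CCC[C@@H](C)C2=O)=C(I)C1=O | intermediate
17 | 2,5-dihydroxy-6-iodo-4-methoxyphenyl 3-[(1R,3R)-1,3-dimethyl-2-oxocyclohexyl]propanoate | COc1cc(O)c(OC(=O)CC[C@@]2(C)CCC[C@@H](C)C2=O)c(I)c1O | intermediate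
18 | 2-iodo-4-methoxy-3,6-bis(trimethylsilyloxy)phenyl 3-[(1R,3R)-1,3-dimethyl-2-oxocyclohexyl]propanoate | COc1cc(O[Si](C)(C)C)c(OC(=O)CC[C@@]2(C)CCC[C@@H](C)C2=O)c(I)c1O[Si](C)(C)C | intermediate
19 | 1-({4-[(1R,3R)-1,3-dimethyl-2-methylidenecyclohexyl]but-1-en-2-yl}oxy)-2-iodo-4-methoxy-3,6-bis(trimethylsilyloxy)benzene | COc1cc(O[Si](C)(C)C)c(OC(=C)CC[C@@]2(C)CCC[C@@H](C)C2=C)c(I)c1O[Si](C)(C)C | intermediate
20 | 2-({4-[(1R,3R)-1,3-dimethyl-2-methylidenecyclohexyl]but-1-en-2-yl}oxy)-3-iodo-5-methoxybenzene-1,4-diol | COc1cc(O)c(OC(=C)CC[C@@]2(C)CCC[C@@H](C)C2=C)c(I)c1O | intermediate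
21 | 1-({4-[(1R,3R)-1,3-dimethyl-2-methylidenecyclohexyl]but-1-en-2-yl}oxy)-3,6-bis{[ethynyldi(propan-2-yl)silyl]oxy}-2-iodo-4-methoxybenzene | COc1cc(O[Si](C#C)(C(C)C)C(C)C)c(OC(=C)CC[C@@]2(C)CCC[C@@H](C)C2=C)c(I)c1O[Si](C#C)(C(C)C)C(C)C | intermediate
22 | tricyclic siloxane: (2S)-chromene with a di(propan-2-yl)silylene bridge from C4 to O5 and an ethynyldi(propan-2-yl)silyl ether on O8 | C[C@]1(CC[C@@]2(C)CCC[C@@H](C)C2=C)C=C3c4c(O1)c(O[Si](C#C)(C(C)C)C(C)C)cc(OC)c4O[Si]3(C(C)C)C(C)C | intermediate
23 | (2S)-2-{2-[(1R,3R)-1,3-dimethyl-2-methylidenecyclohexyl]ethyl}-6-methoxy-2-methyl-2H-chromene-5,8-diol | C=C1[C@H](C)CCC[C@]1(C)CC[C@@]1(C)C=Cc2c(O)c(OC)cc(O)c2O1 | target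

**Count**
Total steps: 13. Longest linear sequence: 10 steps (1, 2, 3, 4, 8, 9, 10, 11, 12, 13).

**Steps most likely to fail**

Step 12. What may go wrong: poor facial discrimination in the enol ether insertion that sets C2, hydride capture at the alkenyl–Pd stage before the pyran ring closes, or reopening of the pyran ring by β-aryloxide elimination from the Pd–CH2 intermediate. The fallback uses known chemistry and a different bond set; it sets out from keto acid 8 and hydroxyquinone 10 and comes back at target 23. Acid 8 is converted into Weinreb amide F1 (EDC·HCl, MeNHOMe·HCl, Et3N), and the ring ketone is methylenated with the ketone-selective Lombardo reagent (Zn, CH2Br2, TiCl4) to give methylene amide F2. MeMgBr then gives methyl ketone F3, a Horner–Wadsworth–Emmons reaction with diethyl cyanomethylphosphonate and NaH gives unsaturated nitrile F4, and iBu2AlH gives enal F5. Condensation of F5 with 10 (pyridine, 90 °C) by the known Knoevenagel/oxa-6π-electrocyclisation sequence of hydroxyquinones gives chromenequinone F6. This closes the pyran ring without control at C2, but the two C2 epimers are diastereomers and should be separable by preparative HPLC; Na2S2O4 then reduces F6 to 23.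

Step 13. What may go wrong: incomplete protodesilylation at the hindered vinylic silicon after the Si–O bonds have been cleaved. The fallback sets out from 22 and comes back at 23. Tamao-type oxidation of the alkenyl–silicon bond (H2O2, KF, KHCO3, THF/MeOH), followed by TBAF in the same flask and a dithionite wash, should give chromanone F7, since the enol formed at C4 tautomerises. NaBH4 reduces it to chromanol F8, a benzylic alcohol with an ortho phenol, which should lose water on gentle heating through the ortho-quinone methide to give 23.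

Step 11. What may go wrong: addition of the freed C8 phenol to the neighbouring enol ether (closure to a benzodioxole ketal), air oxidation of the free hydroquinone during the silyl exchange, or incomplete silylation of the hindered O5 phenol so that only one of the two silyl groups is installed. The fallback never frees the phenols once the enol ether exists; it sets out from 16 and comes back at 21. Quinone 16 is reduced as in step 9 (through 17) and silylated with two equivalents of chloro[di(propan-2-yl)][(trimethylsilyl)ethynyl]silane F9 (made from 12 and lithium (trimethylsilyl)acetylide) and imidazole to give bis-silyl ester F10. The Cp2TiMe2 methylenation is run on F10, whose alkynes are shielded at both ends by silicon, to give enol ether F11. K2CO3 in MeOH at 0 °C should then remove only the carbon-bound trimethylsilyl groups and give 21.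

**Further compounds**
F1 | step 12 | 3-[(1R,3R)-1,3-dimethyl-2-oxocyclohexyl]-N-methoxy-N-methylpropanamide | O=C1[C@H](C)CCC[C@]1(C)CCC(=O)N(C)OC
F2 | step 12 | 3-[(1R,3R)-1,3-dimethyl-2-methylidenecyclohexyl]-N-methoxy-N-methylpropanamide | C=C1[C@H](C)CCC[C@]1(C)CCC(=O)N(C)OC
F3 | step 12 | 4-[(1R,3R)-1,3-dimethyl-2-methylidenecyclohexyl]butan-2-one | C=C1[C@H](C)CCC[C@]1(C)CCC(C)=O
F4 | step 12 | 5-[(1R,3R)-1,3-dimethyl-2-methylidenecyclohexyl]-3-methylpent-2-enenitrile (E/Z mixture) | C=C1[C@H](C)CCC[C@]1(C)CCC(C)=CC#N
F5 | step 12 | 5-[(1R,3R)-1,3-dimethyl-2-methylidenecyclohexyl]-3-methylpent-2-enal (E/Z mixture) | C=C1[C@H](C)CCC[C@]1(C)CCC(C)=CC=O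
F6 | step 12 | (2S)-2-{2-[(1R,3R)-1,3-dimethyl-2-methylidenecyclohexyl]ethyl}-6-methoxy-2-methyl-2H-chromene-5,8-dione | C=C1[C@H](C)CCC[C@]1(C)CC[C@@]1(C)C=CC2=C(O1)C(=O)C=C(OC)C2=O
F7 | step 13 | (2S)-2-{2-[(1R,3R)-1,3-dimethyl-2-methylidenecyclohexyl]ethyl}-5,8-dihydroxy-6-methoxy-2-methyl-2,3-dihydro-4H-chromen-4-one | C=C1[C@H](C)CCC[C@]1(C)CC[C@@]1(C)CC(=O)c2c(O)c(OC)cc(O)c2O1
F8 | step 13 | (2S)-2-{2-[(1R,3R)-1,3-dimethyl-2-methylidenecyclohexyl]ethyl}-6-methoxy-2-methyl-3,4-dihydro-2H-chromene-4,5,8-triol (C4 epimers) | C=C1[C@H](C)CCC[C@]1(C)CC[C@@]1(C)CC(O)c2c(O)c(OC)cc(O)c2O1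
F9 | step 11 | chloro[di(propan-2-yl)][(trimethylsilyl)ethynyl]silane | C[Si](C)(C)C#C[Si](Cl)(C(C)C)C(C)C
F10 | step 11 | 2-iodo-4-methoxy-3,6-bis({di(propan-2-yl)[(trimethylsilyl)ethynyl]silyl}oxy)phenyl 3-[(1R,3R)-1,3-dimethyl-2-oxocyclohexyl]propanoate | COc1cc(O[Si](C#C[Si](C)(C)C)(C(C)C)C(C)C)c(OC(=O)CC[C@@]2(C)CCC[C@@H](C)C2=O)c(I)c1O[Si](C#C[Si](C)(C)C)(C(C)C)C(C)C
F11 | step 11 | 1-({4-[(1R,3R)-1,3-dimethyl-2-methylidenecyclohexyl]but-1-en-2-yl}oxy)-2-iodo-4-methoxy-3,6-bis({di(propan-2-yl)[(trimethylsilyl)ethynyl]silyl}oxy)benzene | COc1cc(O[Si](C#C[Si](C)(C)C)(C(C)C)C(C)C)c(OC(=C)CC[C@@]2(C)CCC[C@@H](C)C2=C)c(I)c1O[Si](C#C[Si](C)(C)C)(C(C)C)C(C)C
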